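(All runs are calculated for substances that don't exist, and the scatter is random.)

At early times the amber flask loses a steady share of its starting material per hour, so I read its table in powers of ten.

common to all: starting material 20 mM; free enzyme 0.01 mol%; added ligand 1.1 µM
- amber: second substrate 0.70 equiv; temperature 37 °C; the very flask that is asked about, followed so far
- teal: second substrate 0.47 equiv; temperature 32 °C; run made earlier
- flask: second substrate 0.700 equiv; temperature 37 °C; time 8.0 d

- amber (time / h: target / %, starting material / %): 25.0: 28, 73; 48.0: 45, 54; 72.0: 61, 40; 96.0: 64, 32; 120: 70, 30; 144: 70, 32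
- teal (time / h: target / %, starting material / %): 2.50: 4, 97; 5.00: 4, 98; 8.00: 3, 98; 10.0: 5, 91; 12.0: 3, 95; 15.0: 9, 90

(standard deviation of a reading: 1.5 percentage points)

- south-east: change nothing and wait 8.0 d more
- south: at 8.0 d add free enzyme, 100 % of the amount charged, then wait 8.0 d
- east: at 8.0 d take out 90 % of the target then present, then wait 8.0 d
- north: at 8.0 d add second substrate, 100 % of the amount charged, then wait 8.0 d
- west: at 8.0 d raise the temperature by 20 K, then wait 8.0 d

- removed target is counted in
- additions bring no volume worth counting

- target, in percent of the starting material first charged, at 8.0 d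
- which option adds most target ("none" when 2 percentage points or less is all one gets) (south-east / south / east / north / west / none)
- target present, with what was taken out counted in, in percent of the starting material first charged, after south-east
- target present, with what was taken out counted in, in percent of the starting material first charged, after south

Let τ be the decade time, the time for starting material to fall tenfold, taken from the common logarithm of what is left. Row one of the amber table gives 183 h, row two 179 h, and row three 181 h. That is one constant within the scatter, and target plus starting material stays near 101 %.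

The last row breaks the pattern. At τ the amber flask should hold 16.0 % of its starting material at 144 h, but it reads 32 %, while target reads 70 % and then 70 %.

So I name C, the ceiling: the charge of the limiting reagent in percent of the starting material, taking one second substrate per target. For this recipe C is 70.0 %. Reaching C takes 0.523 decades, and 8.0 d offers 1.06, twice that. I therefore commit to target at C at 8.0 d and after waiting 8.0 d more. North raises C, whereas south, east and west leave it where it stands. The teal run, with its ceiling of 47.0 %, ends at 9 %, so it doesn't test C.

The forecast says 70 % (67.5 % to 72.5 %), north, 70 % and 70.5 %, on the reading that “the second substrate has run out”.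

The flask gives 69.9 %, then 70.0 % after south-east and 70.0 % after south, and north is best, adding 8.6 percentage points.

    free enzyme → unfolded enzyme (k = 8.30 × 10⁻⁴ h⁻¹, Ea = 263 kJ mol⁻¹)
    starting material + free enzyme ⇌ first complex (K = 130 L mol⁻¹, k = 3.60 × 10⁶ L mol⁻¹ h⁻¹, Ea = 36.0 kJ mol⁻¹, ΔH = 31.0 kJ mol⁻¹)
    first complex → loaded enzyme + first product (k = 380 h⁻¹, Ea = 79.0 kJ mol⁻¹)
    second substrate + loaded enzyme ⇌ second complex (K = 100 L mol⁻¹, k = 2.00 × 10⁶ L mol⁻¹ h⁻¹, Ea = 37.0 kJ mol⁻¹, ΔH = −24.0 kJ mol⁻¹)
    second complex → free enzyme + target (k = 920 h⁻¹, Ea = 87.0 kJ mol⁻¹)
    2 loaded enzyme ⇌ resting dimer, settled at all times (K = 1.70 × 10⁵ L mol⁻¹, ΔH = 1.00 kJ mol⁻¹)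
    free enzyme + added ligand ⇌ idle complex, settled at all times (K = 6.30 × 10⁶ L mol⁻¹, ΔH = −68.0 kJ mol⁻¹)
    2 loaded enzyme → spent catalyst (k = 30000 L mol⁻¹ h⁻¹, Ea = 38.0 kJ mol⁻¹)
    (constants at 37 °C)

The asked flask has come to rest. At 192 h free second substrate stands at 0.19 % of its charge, worth 0.14 points of target. Ten times the time, 1920 h, gives target at 70.0 %, a change of 0.10 points. But C is a roof, not a promise: north lifts it to 100 % yet adds 8.6 points, with spent catalyst at 84.8 % of the catalyst when it is added. With less enzyme the answer parts from C: at 0.0054 mol% of free enzyme the answer at 8.0 d has moved by 5 points.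

The neighbour charged with 1.80 equiv from the start has C at 100 %, starting material now being limiting; it gives 99.7 %.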